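**Assumptions:** 7-hydroxychromone is bought as a catalogue compound (otherwise one extra step from 2,4-dihydroxyacetophenone). The ligand antipode in step 5 is the one that gives 2S; I expect this to be the (S)-biaryl ligand by analogy with the (S)-BINAP/cyclohexenone model, but I have not confirmed it, so check on the first run and switch antipode if needed.

## Retrosynthetic overview

1. Sophoranone ⇐ aromatic Claisen rearrangement of the 7-O-(1,1-dimethylallyl) ether of the flavanone; this forms the C8–prenyl bond and frees the 7-OH, so the ether is the only "protecting group".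
2. That flavanone ether ⇐ Rh-catalysed enantioselective 1,4-arylation that dearomatises the γ-pyrone ring of a 7-alkoxychromone and sets C2 (S), using the unprotected, fully prenylated B-ring boronic acid.
3. Boronic acid ⇐ 4-bromophenol (double ortho-C-prenylation, then borylation). Chromone ether ⇐ 7-hydroxychromone (Cu-assisted propargylation, Lindlar).
4. Rings: none is constructed. The A/C rings enter as the chromone (the C ring becomes the saturated pyranone in the key step) and the B ring enters as 4-bromophenol.

## Route

**Step 1**
Reactants: 1, 4-bromophenol; 2, prenyl bromide (1-bromo-3-methylbut-2-ene)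
Product: 3, 4-bromo-2,6-bis(3-methylbut-2-en-1-yl)phenol
Conditions: NaH (2 × 1.1 equiv), 2 (2 × 1.1 equiv, two charges in one pot), toluene, 0 °C → rt
Reagents that add atoms: prenyl bromide, CC(C)=CCBr
Why: ortho-selective C-alkylation of a sodium phenoxide in a non-polar solvent (tight ion pair, SN2 at the primary carbon, transient cyclohexadienone re-aromatises), and with the para position blocked by Br both ortho positions are prenylated, the O-prenyl ether and mono-prenyl phenol being separable by-products.

**Step 2**
Reactants: 3, 4-bromo-2,6-bis(3-methylbut-2-en-1-yl)phenol; 4, tetrahydroxydiboron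
Product: 5, [4-hydroxy-3,5-bis(3-methylbut-2-en-1-yl)phenyl]boronic acid
Conditions: XPhos Pd G2 (2 mol %), XPhos (4 mol %), KOAc (3 equiv), EtOH, 80 °C; work-up at pH ≈ 6, use without prolonged silica contact
Reagents that add atoms: tetrahydroxydiboron, OB(O)B(O)O
Why: Miyaura-type Pd-catalysed borylation of an electron-rich aryl bromide with B2(OH)4, which tolerates the free hindered phenol and the trisubstituted alkenes (the prenyl groups are meta to Pd, so no intramolecular Heck is possible) and gives the boronic acid directly.

**Step 3**
Reactants: 6, 7-hydroxy-4H-chromen-4-one (7-hydroxychromone); 7, 3-chloro-3-methylbut-1-yne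
Product: 8, 7-[(2-methylbut-3-yn-2-yl)oxy]-4H-chromen-4-one
Conditions: K2CO3, KI, CuI (5 mol %), acetone, 55 °C
Reagents that add atoms: 3-chloro-3-methylbut-1-yne, C#CC(C)(C)Cl
Why: Cu-assisted propargylic substitution (copper acetylide/allenylidene pathway) O-alkylates the acidic 7-OH with the tertiary propargylic chloride, as is routine for umbelliferone-type phenols, and the chromone is stable to K2CO3/acetone.

**Step 4**
Reactants: 8, 7-[(2-methylbut-3-yn-2-yl)oxy]-4H-chromen-4-one
Product: 9, 7-[(2-methylbut-3-en-2-yl)oxy]-4H-chromen-4-one
Conditions: H2 (1 atm, 1 equiv uptake), Lindlar catalyst, quinoline, EtOAc, rt; Et3N-deactivated silica, store cold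
Reagents that add atoms: none
Why: Lindlar semi-hydrogenation reduces the terminal alkyne to the vinyl group while the poisoned catalyst leaves the chromone C2=C3 vinylogous ester untouched.

**Step 5 (key step)**
Reactants: 9, 7-[(2-methylbut-3-en-2-yl)oxy]-4H-chromen-4-one; 5, [4-hydroxy-3,5-bis(3-methylbut-2-en-1-yl)phenyl]boronic acid (1.8 equiv)
Product: 10, (2S)-2-[4-hydroxy-3,5-bis(3-methylbut-2-en-1-yl)phenyl]-7-[(2-methylbut-3-en-2-yl)oxy]-2,3-dihydro-4H-chromen-4-one
Conditions: [Rh(OH)(cod)]2 (2.5 mol %), (S)-MeO-F12-BIPHEP (5.5 mol %), toluene/H2O 10:1, 35 °C, no added base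
Reagents that add atoms: none
Why: Hayashi–Miyaura Rh-catalysed asymmetric 1,4-addition to a chromone, in which the chiral aryl–Rh species carbometalates one enantioface of the C2=C3 bond and protonation of the Rh oxa-π-allyl gives the 2S flavanone, while the base-free medium avoids retro-oxa-Michael or quinone-methide racemisation and leaves the prenyl alkenes and the hindered tert-allyl ether alone.

**Step 6**
Reactants: 10, the (2S)-flavanone 7-O-(1,1-dimethylallyl) ether
Product: 11, sophoranone, (2S)-7-hydroxy-2-[4-hydroxy-3,5-bis(3-methylbut-2-en-1-yl)phenyl]-8-(3-methylbut-2-en-1-yl)-2,3-dihydro-4H-chromen-4-one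
Conditions: degassed toluene (0.02 M), 105–110 °C, sealed tube, base-free; monitor ee by chiral HPLC
Reagents that add atoms: none
Why: aromatic Claisen ([3,3]) rearrangement of the aryl 1,1-dimethylallyl ether gives a C8 dienone that tautomerises to the 7-phenol with a normal prenyl group, C8 being preferred over C6 because O1/C4=O conjugation gives C7–C8 more double-bond character, and C2 is not touched under neutral, aprotic conditions.

## Compound list

1 | 4-bromophenol | Oc1ccc(Br)cc1 | starting material
2 | prenyl bromide | CC(C)=CCBr | starting material
3 | 4-bromo-2,6-bis(3-methylbut-2-en-1-yl)phenol | CC(C)=CCc1cc(Br)cc(CC=C(C)C)c1O | intermediate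
4 | tetrahydroxydiboron | OB(O)B(O)O | starting material
5 | [4-hydroxy-3,5-bis(3-methylbut-2-en-1-yl)phenyl]boronic acid | CC(C)=CCc1cc(B(O)O)cc(CC=C(C)C)c1O | intermediate
6 | 7-hydroxy-4H-chromen-4-one | O=c1ccoc2cc(O)ccc12 | starting material
7 | 3-chloro-3-methylbut-1-yne | C#CC(C)(C)Cl | starting material
8 | 7-[(2-methylbut-3-yn-2-yl)oxy]-4H-chromen-4-one | C#CC(C)(C)Oc1ccc2c(c1)occc2=O | intermediate
9 | 7-[(2-methylbut-3-en-2-yl)oxy]-4H-chromen-4-one | C=CC(C)(C)Oc1ccc2c(c1)occc2=O | intermediate
10 | (2S)-2-[4-hydroxy-3,5-bis(3-methylbut-2-en-1-yl)phenyl]-7-[(2-methylbut-3-en-2-yl)oxy]chroman-4-one | CC(C)=CCc1cc([C@@H]2CC(=O)c3ccc(OC(C)(C)C=C)cc3O2)cc(CC=C(C)C)c1O | intermediate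
11 | sophoranone | CC(C)=CCc1cc([C@@H]2CC(=O)c3ccc(O)c(CC=C(C)C)c3O2)cc(CC=C(C)C)c1O | target

## Summary

Total steps: 6 (convergent, no protecting groups).
Longest linear sequence: 4 steps (6 → 8 → 9 → 10 → 11, or 1 → 3 → 5 → 10 → 11).

Steps most likely to fail:

1. **Step 5.** Risks are protodeboronation of the electron-rich free-phenol boronic acid, sluggish addition to the donor-substituted chromone, Rh insertion/β-aryloxide elimination at the tert-allyl ether, and an unverified sense or level of induction. Fallback: give up the protecting-group-free coupling. Silylate 3 (TBS) before borylation so the nucleophile is a standard non-acidic arylboronic acid, couple it under Rh or the cationic Pd(II)/t-BuPyOx manifold, and remove TBS with Et3N·3HF before step 6 (+2 steps).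

2. **Step 6.** Risks are the C6-prenyl regioisomer, loss of the tert-allyl group by ionisation, and thermal erosion of ee through a p-quinone methide or chalcone. Fallback: reverse the order of events. Run the Claisen rearrangement on chromone 9, where chromone bond fixation directs to C8 and no stereocentre exists, then protect the 7-OH as TBS, do the asymmetric arylation, and finish with buffered fluoride (+2 steps).

3. **Step 1.** Risks are a modest yield and mixtures of O-alkyl, mono-prenyl and gem-diprenyl dienone products. Fallback: change the C–C bond-forming logic. Make 4-bromo-2,6-diallylphenol by two rounds of O-allylation/thermal Claisen from 1, then convert both allyl groups to prenyl by cross-metathesis with 2-methyl-2-butene (Grubbs II).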